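**Plan**

1. Numbering (cembrane): carbocycle C1–C14; lactone C16(=O)–O–C3 with C15(CH3) on C1; C4(CH3)(OH); C7–OH; C8=C19H2; oxirane C11–C12 with CH3 on C12.
2. Retrosynthetic cuts, in order: the oxirane C–C bond C11–C12 (also a bond of the 14-membered ring); C7–C8; the lactone O–C3 bond; C5–C6; C3–C4; the ring bond of limonene oxide that links C3 to C12.
3. Feature used: C12 carries CH3 and O, and C11 carries one H, so C12 is a latent methyl ketone and C11 a latent sulfonium-ylide carbon. One ylide–carbonyl event makes the bond shared by the three-membered ring and the 14-membered ring.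
4. Forward: (+)-limonene oxide gives C1 with the C12 ketone arm and the C3 aldehyde; the C3–C7 chain comes from alkenylation and Claisen rearrangement; then the δ-lactone; then the C8–C11 piece by Ni/Cr coupling; carbocycle and oxirane are closed together last.
5. Stereochemistry: C1 from (R)-limonene; C3 and C4 from a reagent-controlled epoxidation and invertive lactonisation; C15 by equilibration; C7 by a ligand-controlled coupling; C11 and C12 in the key step.

Key step: step 17

Assumption: in step 13 the (R)-configured oxazoline–sulfonamide ligand is taken to direct the alkenyl group to the Re face of the aldehyde; if the sense proves opposite, the (S)-ligand is used and nothing else changes.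

**Route**

Step 1
Reactants: 1 (+)-limonene oxide (commercial cis/trans mixture)
Product: 2 (3R)-6-oxo-3-(prop-1-en-2-yl)heptanal
Conditions: H5IO6 (1.2 equiv), THF/H2O, 0 °C → rt
Reagents that add atoms: water, O
Why: Periodic acid hydrolyses the trisubstituted oxirane to the diol and cleaves it (Malaprade-type glycol cleavage) to the methyl ketone and the aldehyde, leaving the C1 stereocentre (C4 of limonene) untouched.

Step 2
Reactants: 2 (3R)-6-oxo-3-(prop-1-en-2-yl)heptanal; 3 2-bromopropene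
Product: 4 (5R,7RS)-7-hydroxy-8-methyl-5-(prop-1-en-2-yl)non-8-en-2-one
Conditions: CrCl2 (4 equiv), NiCl2 (2 mol %), DMF, rt
Reagents that add atoms: 2-bromopropene (3), CC(Br)=C
Why: Nozaki–Hiyama–Kishi alkenylation adds the isopropenyl group to the aldehyde and leaves the methyl ketone alone; the new carbinol centre (C3) forms unselectively and is erased in step 4.

Step 3
Reactants: 4 (5R,7RS)-7-hydroxy-8-methyl-5-(prop-1-en-2-yl)non-8-en-2-one
Product: 5 (3RS,5R)-2-methyl-7-(2-methyl-1,3-dioxolan-2-yl)-5-(prop-1-en-2-yl)hept-1-en-3-ol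
Conditions: HOCH2CH2OH, PPTS (cat.), benzene, reflux (Dean–Stark)
Reagents that add atoms: ethylene glycol, OCCO
Why: Acid-catalysed dioxolane formation masks the C12 ketone against the borane, hydride and organometallic reagents of steps 5, 10 and 13, and the secondary allylic alcohol should not ionise under PPTS.

Step 4
Reactants: 5 (3RS,5R)-2-methyl-7-(2-methyl-1,3-dioxolan-2-yl)-5-(prop-1-en-2-yl)hept-1-en-3-ol; 6 N,N-dimethylacetamide dimethyl acetal
Product: 8 (4E,7R)-N,N,4-trimethyl-9-(2-methyl-1,3-dioxolan-2-yl)-7-(prop-1-en-2-yl)non-4-enamide, via ketene N,O-acetal 7 (not isolated)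
Conditions: xylene, 140 °C
Reagents that add atoms: N,N-dimethylacetamide dimethyl acetal (6), COC(C)(OC)N(C)C
Why: Eschenmoser–Claisen rearrangement through a chair transition state with the C2 chain equatorial should give the (3E)-trisubstituted olefin and adds C6–C7 as an amide that stays inert until step 10.

Step 5
Reactants: 8 (4E,7R)-N,N,4-trimethyl-9-(2-methyl-1,3-dioxolan-2-yl)-7-(prop-1-en-2-yl)non-4-enamide
Product: 10 (4E,7R)-7-[(2RS)-1-hydroxypropan-2-yl]-N,N,4-trimethyl-9-(2-methyl-1,3-dioxolan-2-yl)non-4-enamide, via B-alkyl-9-BBN adduct 9 (not isolated)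
Conditions: 9-BBN (1.2 equiv), THF, 0 °C → rt; then NaOH, H2O2, 0 °C
Reagents that add atoms: hydrogen peroxide, OO
Why: Anti-Markovnikov hydroboration–oxidation with 9-BBN takes the 1,1-disubstituted isopropenyl group much faster than the trisubstituted olefin or the tertiary amide; C15 forms as an epimer mixture that is corrected in step 8.

Step 6
Reactants: 10 (4E,7R)-7-[(2RS)-1-hydroxypropan-2-yl]-N,N,4-trimethyl-9-(2-methyl-1,3-dioxolan-2-yl)non-4-enamide
Product: 11 (2RS,3R,5E)-9-(dimethylamino)-2,6-dimethyl-3-[2-(2-methyl-1,3-dioxolan-2-yl)ethyl]-9-oxonon-5-enoic acid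
Conditions: TEMPO (cat.), PhI(OAc)2 (2.5 equiv), MeCN/pH 7 buffer, rt
Reagents that add atoms: water, O
Why: TEMPO/PhI(OAc)2 oxidation of the primary alcohol through the aldehyde hydrate gives the acid without touching the olefin, the ketal or the amide.

Step 7
Reactants: 11 (2RS,3R,5E)-9-(dimethylamino)-2,6-dimethyl-3-[2-(2-methyl-1,3-dioxolan-2-yl)ethyl]-9-oxonon-5-enoic acid
Product: 12 (2RS,3R)-4-{(2S,3S)-3-[3-(dimethylamino)-3-oxopropyl]-3-methyloxiran-2-yl}-2-methyl-3-[2-(2-methyl-1,3-dioxolan-2-yl)ethyl]butanoic acid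
Conditions: L-fructose-derived Shi ketone (enantiomer of the usual catalyst, from L-sorbose; 30 mol %), Oxone (2KHSO5·KHSO4·K2SO4), K2CO3, Bu4NHSO4 (cat.), MeCN/DMM/aq. Na2B4O7, 0 °C; work-up at pH 5, 0 °C, used at once
Reagents that add atoms: potassium peroxymonosulfate (active part of Oxone), [K+].[O-]S(=O)(=O)OO
Why: Shi epoxidation of the E-trisubstituted olefin through the spiro transition state should give the (3S,4S)-oxirane under reagent control (the D-fructose catalyst gives the R,R series with such olefins), and the carboxylate is inert at pH 10.5.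

Step 8
Reactants: 12 (2RS,3R)-4-{(2S,3S)-3-[3-(dimethylamino)-3-oxopropyl]-3-methyloxiran-2-yl}-2-methyl-3-[2-(2-methyl-1,3-dioxolan-2-yl)ethyl]butanoic acid
Product: 14 (4S)-4-hydroxy-N,N-dimethyl-4-{(2R,4R,5S)-5-methyl-4-[2-(2-methyl-1,3-dioxolan-2-yl)ethyl]-6-oxooxan-2-yl}pentanamide, via C15-epimeric hydroxy lactone 13 (not isolated)
Conditions: Cs2CO3 (1.2 equiv), DMF, 70 °C; then DBU, 70 °C
Reagents that add atoms: none
Why: With no acid present only the carboxylate is nucleophilic (the amide carbonyl cannot open the oxirane at C4), so it should attack the less hindered C3 in a 6-exo-tet SN2 lactonisation with inversion (3R, C4–OH 4S), and DBU then equilibrates C15 through the lactone enolate to the epimer with the methyl equatorial and trans to the C1 side chain (15S).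

Step 9
Reactants: 14 (4S)-4-hydroxy-N,N-dimethyl-4-{(2R,4R,5S)-5-methyl-4-[2-(2-methyl-1,3-dioxolan-2-yl)ethyl]-6-oxooxan-2-yl}pentanamide
Product: 15 (4S)-4-[(tert-butyldimethylsilyl)oxy]-N,N-dimethyl-4-{(2R,4R,5S)-5-methyl-4-[2-(2-methyl-1,3-dioxolan-2-yl)ethyl]-6-oxooxan-2-yl}pentanamide
Conditions: TBSOTf, 2,6-lutidine, CH2Cl2, 0 °C → rt
Reagents that add atoms: tert-butyldimethylsilyl triflate, CC(C)(C)[Si](C)(C)OS(=O)(=O)C(F)(F)F
Why: Silyl triflate silylation of the tertiary alcohol is needed so that the aldehyde made in step 10 cannot close to a five-membered lactol with O4, and so that no alkoxide sits next to the lactone in step 17.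

Step 10
Reactants: 15 (4S)-4-[(tert-butyldimethylsilyl)oxy]-N,N-dimethyl-4-{(2R,4R,5S)-5-methyl-4-[2-(2-methyl-1,3-dioxolan-2-yl)ethyl]-6-oxooxan-2-yl}pentanamide
Product: 16 (4S)-4-[(tert-butyldimethylsilyl)oxy]-4-{(2R,4R,5S)-5-methyl-4-[2-(2-methyl-1,3-dioxolan-2-yl)ethyl]-6-oxooxan-2-yl}pentanal
Conditions: Cp2Zr(H)Cl (1.8 equiv), THF, rt; aqueous work-up
Reagents that add atoms: none
Why: Schwartz reagent reduces tertiary amides to aldehydes (hydrozirconation of the amide C=O, then hydrolysis of the N,O-acetal) and should leave the lactone, ketal and silyl ether untouched.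

Step 11
Reactants: 17 pent-4-yn-1-ol
Product: 18 4-iodopent-4-en-1-ol
Conditions: NaI, TMSCl, H2O, MeCN, rt
Reagents that add atoms: sodium iodide, [Na+].[I-]
Why: Markovnikov hydroiodination of the terminal alkyne by HI generated in situ gives the 2-iodo-1-alkene.

Step 12
Reactants: 18 4-iodopent-4-en-1-ol
Product: 19 triethyl[(4-iodopent-4-en-1-yl)oxy]silane
Conditions: TESCl, imidazole, CH2Cl2, 0 °C
Reagents that add atoms: chlorotriethylsilane, CC[Si](Cl)(CC)CC
Why: Standard silylation; the primary TES ether is chosen because mild acid removes it in step 15 beside the two TBS ethers.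

Step 13
Reactants: 16 (4S)-4-[(tert-butyldimethylsilyl)oxy]-4-{(2R,4R,5S)-5-methyl-4-[2-(2-methyl-1,3-dioxolan-2-yl)ethyl]-6-oxooxan-2-yl}pentanal; 19 triethyl[(4-iodopent-4-en-1-yl)oxy]silane
Product: 20 (3S,4R,6R)-6-{(2S,5S)-2-[(tert-butyldimethylsilyl)oxy]-5-hydroxy-6-methylidene-9-[(triethylsilyl)oxy]nonan-2-yl}-3-methyl-4-[2-(2-methyl-1,3-dioxolan-2-yl)ethyl]oxan-2-one
Conditions: CrCl2 (3 equiv), N-{2-[(4R)-4-isopropyl-4,5-dihydro-1,3-oxazol-2-yl]-6-methylphenyl}methanesulfonamide (3.3 equiv), Et3N (3.3 equiv), NiCl2 (cat.), THF, rt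
Reagents that add atoms: triethyl[(4-iodopent-4-en-1-yl)oxy]silane (19), C=C(I)CCCO[Si](CC)(CC)CC
Why: Asymmetric Nozaki–Hiyama–Kishi coupling, in which the alkenylchromium species adds to the aldehyde inside the chiral sulfonamide–chromium complex, should set (7S) by Re-face attack under ligand control (the nearest stereocentre, C4, is three bonds away), and organochromium reagents do not attack the lactone or ketal.

Step 14
Reactants: 20 (3S,4R,6R)-6-{(2S,5S)-2-[(tert-butyldimethylsilyl)oxy]-5-hydroxy-6-methylidene-9-[(triethylsilyl)oxy]nonan-2-yl}-3-methyl-4-[2-(2-methyl-1,3-dioxolan-2-yl)ethyl]oxan-2-one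
Product: 21 (3S,4R,6R)-6-{(2S,5S)-2,5-bis[(tert-butyldimethylsilyl)oxy]-6-methylidene-9-[(triethylsilyl)oxy]nonan-2-yl}-3-methyl-4-[2-(2-methyl-1,3-dioxolan-2-yl)ethyl]oxan-2-one
Conditions: TBSOTf, 2,6-lutidine, CH2Cl2, –78 °C
Reagents that add atoms: tert-butyldimethylsilyl triflate, CC(C)(C)[Si](C)(C)OS(=O)(=O)C(F)(F)F
Why: Silylation of the secondary allylic alcohol ensures that neither the hydroxyl nor its alkoxide can displace the C11 leaving group (six-membered ether) in steps 16 and 17.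

Step 15
Reactants: 21 (3S,4R,6R)-6-{(2S,5S)-2,5-bis[(tert-butyldimethylsilyl)oxy]-6-methylidene-9-[(triethylsilyl)oxy]nonan-2-yl}-3-methyl-4-[2-(2-methyl-1,3-dioxolan-2-yl)ethyl]oxan-2-one
Product: 22 (3S,4R,6R)-6-{(2S,5S)-2,5-bis[(tert-butyldimethylsilyl)oxy]-9-hydroxy-6-methylidenenonan-2-yl}-3-methyl-4-(3-oxobutyl)oxan-2-one
Conditions: PPTS (cat.), acetone/H2O, 45 °C
Reagents that add atoms: water, O
Why: Mild acid hydrolysis should remove the primary TES ether and the dioxolane together, while the secondary and tertiary TBS ethers survive.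

Step 16
Reactants: 22 (3S,4R,6R)-6-{(2S,5S)-2,5-bis[(tert-butyldimethylsilyl)oxy]-9-hydroxy-6-methylidenenonan-2-yl}-3-methyl-4-(3-oxobutyl)oxan-2-one
Product: 24 {(5S,8S)-5,8-bis[(tert-butyldimethylsilyl)oxy]-4-methylidene-8-[(2R,4R,5S)-5-methyl-6-oxo-4-(3-oxobutyl)oxan-2-yl]nonyl}diphenylsulfonium triflate, via primary triflate 23 (not isolated)
Conditions: Tf2O, 2,6-di-tert-butyl-4-methylpyridine, CH2Cl2, –78 °C; then Ph2S (10 equiv), –78 °C → rt
Reagents that add atoms: triflic anhydride, O=S(=O)(OS(=O)(=O)C(F)(F)F)C(F)(F)F; diphenyl sulfide, c1ccc(cc1)Sc1ccccc1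
Why: The primary alkyl triflate S-alkylates diphenyl sulfide (SN2) to the alkyldiphenylsulfonium triflate, and diphenyl sulfide is chosen because the only α-hydrogens of the salt are then those at C11.

Step 17
Reactants: 24 {(5S,8S)-5,8-bis[(tert-butyldimethylsilyl)oxy]-4-methylidene-8-[(2R,4R,5S)-5-methyl-6-oxo-4-(3-oxobutyl)oxan-2-yl]nonyl}diphenylsulfonium triflate
Product: 27 (1R,3R,4S,7S,11S,12S,15S)-4,7-bis[(tert-butyldimethylsilyl)oxy]-11,12-epoxycembr-8(19)-en-16,3-olide, via sulfonium ylide 25 (not isolated), via betaine 26 (not isolated)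
Conditions: KN(SiMe3)2 (1.0 equiv, added over 2 h), THF (1 mM), –78 °C; then –78 → –20 °C
Reagents that add atoms: none
Why: Proposed new method: KN(SiMe3)2 removes a C11 proton next to the diphenylsulfonium group, the ylide carbon adds to the C12 methyl-ketone carbonyl to give betaine 26, and the C12 alkoxide then displaces diphenyl sulfide from C11 with inversion; the closest known reaction type is the Corey–Chaykovsky epoxidation of ketones by diphenylsulfonium alkylides, known between two molecules and in small-ring epoxy-annulations but not as a macrocyclisation. The 14-membered carbocycle (C1 to C14) is closed in the C–C bond-forming addition, in which the ylide carbon attacks a carbonyl whose oxygen stays outside the new ring (exo-trig), and the oxirane is closed by the following 3-exo-tet substitution, so the bond shared by both rings is made once. C11 and C12 arise together: the trans relation of C10 and C13 on the oxirane should follow because the displacement needs S+ and O– antiperiplanar, and in that conformation of the cyclic betaine the long tether is least strained with C10 and C13 anti and the Ph2S+ group on the outside of the ring. The facial sense at the ketone, and so the absolute (11S,12S) configuration, is under substrate control by the seco chain, which is folded by the cis-disubstituted lactone next to the ketone arm (C1 is three bonds from C12) and by the silyloxy-bearing C4 and C7; this is the least certain element, the other trans-oxirane being the expected by-product. The step needs site-selective deprotonation, secured by the large acidity gap between the sulfonium α-CH2 and the ketone or lactone α-CH and by adding one equivalent of base slowly to the substrate so that base is never in excess, and cyclisation over oligomerisation, secured by 1 mM concentration at a temperature where the ylide is stable.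

Step 18
Reactants: 27 (1R,3R,4S,7S,11S,12S,15S)-4,7-bis[(tert-butyldimethylsilyl)oxy]-11,12-epoxycembr-8(19)-en-16,3-olide
Product: 28 (1R,3R,4S,7S,11S,12S,15S)-11,12-epoxy-4,7-dihydroxycembr-8(19)-en-16,3-olide (CNP0262409.2)
Conditions: TBAF, AcOH, THF, rt → 40 °C
Reagents that add atoms: none
Why: Fluoride cleaves both Si–O bonds, and buffering with acetic acid should keep the lactone and the oxirane intact and prevent transannular attack of an alkoxide on the oxirane.

**Compound list**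

1 | (+)-limonene oxide, (4R)-1-methyl-4-(prop-1-en-2-yl)-7-oxabicyclo[4.1.0]heptane, cis/trans mixture at the oxirane | CC(=C)[C@@H]1CCC2(C)OC2C1 | starting material
2 | (3R)-6-oxo-3-(prop-1-en-2-yl)heptanal | CC(=C)[C@@H](CC=O)CCC(C)=O | intermediate
3 | 2-bromopropene | CC(Br)=C | starting material
4 | (5R,7RS)-7-hydroxy-8-methyl-5-(prop-1-en-2-yl)non-8-en-2-one | CC(=C)[C@@H](CC(O)C(C)=C)CCC(C)=O | intermediate
5 | (3RS,5R)-2-methyl-7-(2-methyl-1,3-dioxolan-2-yl)-5-(prop-1-en-2-yl)hept-1-en-3-ol | CC(=C)[C@@H](CC(O)C(C)=C)CCC1(C)OCCO1 | intermediate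
6 | N,N-dimethylacetamide dimethyl acetal | COC(C)(OC)N(C)C | starting material
7 | ketene N,O-acetal of 5 (1-(dimethylamino)vinyl ether of the allylic alcohol; formed in situ) | C=C(N(C)C)OC(C(C)=C)C[C@@H](CCC1(C)OCCO1)C(C)=C | intermediate
8 | (4E,7R)-N,N,4-trimethyl-9-(2-methyl-1,3-dioxolan-2-yl)-7-(prop-1-en-2-yl)non-4-enamide | CN(C)C(=O)CC/C(C)=C/C[C@@H](CCC1(C)OCCO1)C(C)=C | intermediate
9 | B-alkyl-9-borabicyclo[3.3.1]nonane adduct of 8 (boron on the former isopropenyl CH2; formed in situ) | CN(C)C(=O)CC/C(C)=C/C[C@@H](CCC1(C)OCCO1)C(C)CB1C2CCCC1CCC2 | intermediate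
10 | (4E,7R)-7-[(2RS)-1-hydroxypropan-2-yl]-N,N,4-trimethyl-9-(2-methyl-1,3-dioxolan-2-yl)non-4-enamide | CN(C)C(=O)CC/C(C)=C/C[C@@H](CCC1(C)OCCO1)C(C)CO | intermediate
11 | (2RS,3R,5E)-9-(dimethylamino)-2,6-dimethyl-3-[2-(2-methyl-1,3-dioxolan-2-yl)ethyl]-9-oxonon-5-enoic acid | CN(C)C(=O)CC/C(C)=C/C[C@@H](CCC1(C)OCCO1)C(C)C(=O)O | intermediate
12 | (2RS,3R)-4-{(2S,3S)-3-[3-(dimethylamino)-3-oxopropyl]-3-methyloxiran-2-yl}-2-methyl-3-[2-(2-methyl-1,3-dioxolan-2-yl)ethyl]butanoic acid | CN(C)C(=O)CC[C@]1(C)O[C@H]1C[C@@H](CCC2(C)OCCO2)C(C)C(=O)O | intermediate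
13 | (4S)-4-hydroxy-N,N-dimethyl-4-{(2R,4R,5RS)-5-methyl-4-[2-(2-methyl-1,3-dioxolan-2-yl)ethyl]-6-oxooxan-2-yl}pentanamide (C15 epimer mixture; formed in situ) | CC1(CC[C@@H]2C[C@@H](OC(=O)C2C)[C@@](C)(O)CCC(=O)N(C)C)OCCO1 | intermediate
14 | (4S)-4-hydroxy-N,N-dimethyl-4-{(2R,4R,5S)-5-methyl-4-[2-(2-methyl-1,3-dioxolan-2-yl)ethyl]-6-oxooxan-2-yl}pentanamide | CC1(CC[C@@H]2C[C@@H](OC(=O)[C@H]2C)[C@@](C)(O)CCC(=O)N(C)C)OCCO1 | intermediate
15 | (4S)-4-[(tert-butyldimethylsilyl)oxy]-N,N-dimethyl-4-{(2R,4R,5S)-5-methyl-4-[2-(2-methyl-1,3-dioxolan-2-yl)ethyl]-6-oxooxan-2-yl}pentanamide | CC1(CC[C@@H]2C[C@@H](OC(=O)[C@H]2C)[C@@](C)(O[Si](C)(C)C(C)(C)C)CCC(=O)N(C)C)OCCO1 | intermediate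
16 | (4S)-4-[(tert-butyldimethylsilyl)oxy]-4-{(2R,4R,5S)-5-methyl-4-[2-(2-methyl-1,3-dioxolan-2-yl)ethyl]-6-oxooxan-2-yl}pentanal | CC1(CC[C@@H]2C[C@@H](OC(=O)[C@H]2C)[C@@](C)(O[Si](C)(C)C(C)(C)C)CCC=O)OCCO1 | intermediate
17 | pent-4-yn-1-ol | C#CCCCO | starting material
18 | 4-iodopent-4-en-1-ol | C=C(I)CCCO | intermediate
19 | triethyl[(4-iodopent-4-en-1-yl)oxy]silane | C=C(I)CCCO[Si](CC)(CC)CC | intermediate
20 | (3S,4R,6R)-6-{(2S,5S)-2-[(tert-butyldimethylsilyl)oxy]-5-hydroxy-6-methylidene-9-[(triethylsilyl)oxy]nonan-2-yl}-3-methyl-4-[2-(2-methyl-1,3-dioxolan-2-yl)ethyl]oxan-2-one | CC1(CC[C@@H]2C[C@@H](OC(=O)[C@H]2C)[C@@](C)(O[Si](C)(C)C(C)(C)C)CC[C@H](O)C(=C)CCCO[Si](CC)(CC)CC)OCCO1 | intermediate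
21 | (3S,4R,6R)-6-{(2S,5S)-2,5-bis[(tert-butyldimethylsilyl)oxy]-6-methylidene-9-[(triethylsilyl)oxy]nonan-2-yl}-3-methyl-4-[2-(2-methyl-1,3-dioxolan-2-yl)ethyl]oxan-2-one | CC1(CC[C@@H]2C[C@@H](OC(=O)[C@H]2C)[C@@](C)(O[Si](C)(C)C(C)(C)C)CC[C@H](O[Si](C)(C)C(C)(C)C)C(=C)CCCO[Si](CC)(CC)CC)OCCO1 | intermediate
22 | (3S,4R,6R)-6-{(2S,5S)-2,5-bis[(tert-butyldimethylsilyl)oxy]-9-hydroxy-6-methylidenenonan-2-yl}-3-methyl-4-(3-oxobutyl)oxan-2-one | CC(=O)CC[C@@H]1C[C@@H](OC(=O)[C@H]1C)[C@@](C)(O[Si](C)(C)C(C)(C)C)CC[C@H](O[Si](C)(C)C(C)(C)C)C(=C)CCCO | intermediate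
23 | primary triflate of 22 (formed in situ) | CC(=O)CC[C@@H]1C[C@@H](OC(=O)[C@H]1C)[C@@](C)(O[Si](C)(C)C(C)(C)C)CC[C@H](O[Si](C)(C)C(C)(C)C)C(=C)CCCOS(=O)(=O)C(F)(F)F | intermediate
24 | {(5S,8S)-5,8-bis[(tert-butyldimethylsilyl)oxy]-4-methylidene-8-[(2R,4R,5S)-5-methyl-6-oxo-4-(3-oxobutyl)oxan-2-yl]nonyl}diphenylsulfonium triflate | CC(=O)CC[C@@H]1C[C@@H](OC(=O)[C@H]1C)[C@@](C)(O[Si](C)(C)C(C)(C)C)CC[C@H](O[Si](C)(C)C(C)(C)C)C(=C)CCC[S+](c1ccccc1)c1ccccc1.[O-]S(=O)(=O)C(F)(F)F | intermediate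
25 | sulfonium ylide of 24 (carbanion at C11; formed in situ) | CC(=O)CC[C@@H]1C[C@@H](OC(=O)[C@H]1C)[C@@](C)(O[Si](C)(C)C(C)(C)C)CC[C@H](O[Si](C)(C)C(C)(C)C)C(=C)CC[CH-][S+](c1ccccc1)c1ccccc1 | intermediate
26 | macrocyclic betaine, (11R,12S)-11-(diphenylsulfonio)-12-oxido derivative of the bis-silyl cembrenolide (formed in situ) | C=C1CC[C@@H]([S+](c2ccccc2)c2ccccc2)[C@@](C)([O-])CC[C@@H]2C[C@@H](OC(=O)[C@H]2C)[C@@](C)(O[Si](C)(C)C(C)(C)C)CC[C@@H]1O[Si](C)(C)C(C)(C)C | intermediate
27 | (1R,3R,4S,7S,11S,12S,15S)-4,7-bis[(tert-butyldimethylsilyl)oxy]-11,12-epoxycembr-8(19)-en-16,3-olide | C=C1CC[C@@H]2O[C@@]2(C)CC[C@@H]2C[C@@H](OC(=O)[C@H]2C)[C@@](C)(O[Si](C)(C)C(C)(C)C)CC[C@@H]1O[Si](C)(C)C(C)(C)C | intermediate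
28 | (1R,3R,4S,7S,11S,12S,15S)-11,12-epoxy-4,7-dihydroxycembr-8(19)-en-16,3-olide (CNP0262409.2) | C=C1CC[C@@H]2O[C@@]2(C)CC[C@@H]2C[C@@H](OC(=O)[C@H]2C)[C@@](C)(O)CC[C@@H]1O | target

**Count**

Total steps: 18. Longest linear sequence: 16 (steps 1–10 and 13–18).

**Steps most likely to fail**

Step 17. The risk is poor facial selectivity in the ylide addition, or decay and oligomerisation of the ylide before the slow ring closure. The fallback closes the ring as an olefin and adds the oxygen afterwards under reagent control. It sets out from 22. Dess–Martin oxidation of the primary alcohol gives the keto aldehyde (3S,4R,6R)-6-{(2S,5S)-2,5-bis[(tert-butyldimethylsilyl)oxy]-6-methylidene-9-oxononan-2-yl}-3-methyl-4-(3-oxobutyl)oxan-2-one F1. Intramolecular McMurry coupling with low-valent titanium (TiCl3(DME)1.5, zinc–copper couple, DME, reflux, slow addition) gives the macrocyclic olefin (1R,3R,4S,7S,11E,15S)-4,7-bis[(tert-butyldimethylsilyl)oxy]cembra-8(19),11-dien-16,3-olide F2. Epoxidation with the L-fructose-derived Shi ketone and Oxone, as in step 7, should take the trisubstituted ring olefin in preference to the C8 methylidene group and comes back to the route at 27.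

Step 8. The risk is sluggish or non-regioselective opening of the oxirane by the weakly nucleophilic carboxylate, or incomplete equilibration at C15. The fallback makes the C3–O bond with an alkoxide and brings in the carbonyl afterwards. It sets out from 10. Shi epoxidation as in step 7 gives the epoxy alcohol 3-[(2S,3S)-3-{(2R)-2-[(2RS)-1-hydroxypropan-2-yl]-4-(2-methyl-1,3-dioxolan-2-yl)butyl}-2-methyloxiran-2-yl]-N,N-dimethylpropanamide F3. KOt-Bu in THF closes the ring by 6-exo attack of the primary alkoxide at C3 with inversion, which gives the oxane (4S)-4-hydroxy-N,N-dimethyl-4-{(2R,4R,5RS)-5-methyl-4-[2-(2-methyl-1,3-dioxolan-2-yl)ethyl]oxan-2-yl}pentanamide F4. RuCl3/NaIO4 oxidises the ring O–CH2 group to the lactone carbonyl and gives the epimer mixture 13; DBU equilibration as in step 8 comes back to the route at 14.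

Step 16. The risk is attack of the C7 silyl ether oxygen on the primary triflate (six-membered cyclic ether with loss of the silyl group) in competition with the slow S-alkylation of the weakly nucleophilic diphenyl sulfide. The fallback makes the carbon–sulfur bond first and forms the sulfonium by S-arylation. It sets out from 22. Thioetherification with PhSSPh/PBu3 in THF gives the phenyl sulfide (3S,4R,6R)-6-{(2S,5S)-2,5-bis[(tert-butyldimethylsilyl)oxy]-6-methylidene-9-(phenylsulfanyl)nonan-2-yl}-3-methyl-4-(3-oxobutyl)oxan-2-one F5. Copper-catalysed S-phenylation with diphenyliodonium triflate (Cu(OAc)2 cat., 1,2-dichloroethane, 80 °C) comes back to the route at 24.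

**Further compounds**

F1 | step 17 | (3S,4R,6R)-6-{(2S,5S)-2,5-bis[(tert-butyldimethylsilyl)oxy]-6-methylidene-9-oxononan-2-yl}-3-methyl-4-(3-oxobutyl)oxan-2-one | CC(=O)CC[C@@H]1C[C@@H](OC(=O)[C@H]1C)[C@@](C)(O[Si](C)(C)C(C)(C)C)CC[C@H](O[Si](C)(C)C(C)(C)C)C(=C)CCC=O
F2 | step 17 | (1R,3R,4S,7S,11E,15S)-4,7-bis[(tert-butyldimethylsilyl)oxy]cembra-8(19),11-dien-16,3-olide | C=C1CC/C=C(C)/CC[C@@H]2C[C@@H](OC(=O)[C@H]2C)[C@@](C)(O[Si](C)(C)C(C)(C)C)CC[C@@H]1O[Si](C)(C)C(C)(C)C
F3 | step 8 | 3-[(2S,3S)-3-{(2R)-2-[(2RS)-1-hydroxypropan-2-yl]-4-(2-methyl-1,3-dioxolan-2-yl)butyl}-2-methyloxiran-2-yl]-N,N-dimethylpropanamide | CN(C)C(=O)CC[C@]1(C)O[C@H]1C[C@@H](CCC2(C)OCCO2)C(C)CO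
F4 | step 8 | (4S)-4-hydroxy-N,N-dimethyl-4-{(2R,4R,5RS)-5-methyl-4-[2-(2-methyl-1,3-dioxolan-2-yl)ethyl]oxan-2-yl}pentanamide | CC1(CC[C@@H]2C[C@@H](OCC2C)[C@@](C)(O)CCC(=O)N(C)C)OCCO1
F5 | step 16 | (3S,4R,6R)-6-{(2S,5S)-2,5-bis[(tert-butyldimethylsilyl)oxy]-6-methylidene-9-(phenylsulfanyl)nonan-2-yl}-3-methyl-4-(3-oxobutyl)oxan-2-one | CC(=O)CC[C@@H]1C[C@@H](OC(=O)[C@H]1C)[C@@](C)(O[Si](C)(C)C(C)(C)C)CC[C@H](O[Si](C)(C)C(C)(C)C)C(=C)CCCSc1ccccc1
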